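**Assumption (one line):** the target is taken exactly as drawn (2,3-cis dihydrobenzofuran, 2R,3R; oxolane 3S,4R,5R with aryl, CH2OH and benzyl all cis); for each chiral catalyst the antipode named is assumed to give the drawn sense, and its mirror image is used if it does not.

## Retrosynthetic overview

1. Target 28 ⇐ desilylation of 27 ⇐ ring contraction of the six-membered 1,3-oxaborinane alkenyl borate 25: a Pd-aryl-triggered 1,2-shift of the O–CH2 carbon from boron to carbon closes the oxolane, attaches ring A (as aryl bromide 4) and sets the carbinol carbon.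
2. Borate 25 ⇐ bromoalkene boronate 23 ⇐ 1,2-syn homoallylic alcohol 20 ⇐ Cu-catalysed borylative coupling of aldehyde 16 with silyloxyallene 18 (sets oxolane C4 and C5).
3. Aldehyde 16 ⇐ cis-dihydrobenzofuran ester 12 ⇐ Rh-carbene C–H insertion of aryl diazoacetate 11 ⇐ aryl iodide 9 + ethyl diazoacetate 10; 9 ⇐ phenol 8 + benzyl alcohol 7.
4. All three arenes ⇐ catechol 1 via guaiacol 2 and 4-bromoguaiacol 3.
5. Ring order: dihydrobenzofuran first (step 8), oxolane last (step 16).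

Abbreviations: TIPS = tri(propan-2-yl)silyl; Bpin = 4,4,5,5-tetramethyl-1,3,2-dioxaborolan-2-yl; "DHB" = the (2R,3R)-7-methoxy-2-[3-methoxy-4-(TIPS-oxy)phenyl]-3-[(TIPS-oxy)methyl]-2,3-dihydro-1-benzofuran-5-yl group. Oxolane numbering: O1, C2 (CH2), C3 (C–OH), C4 (CH–CH2O), C5 (CH–aryl).

## Route

Step 1
Reactants: 1 catechol
Product: 2 2-methoxyphenol (guaiacol)
Conditions: MeI (1.0 equiv), K2CO3, acetone, reflux
Reagents that add atoms: iodomethane, CI
Why: Williamson mono-O-methylation with one equivalent of MeI gives the monoether, separated from dimethyl ether and catechol by base extraction.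

Step 2
Reactants: 2 guaiacol
Product: 3 4-bromo-2-methoxyphenol
Conditions: NBS, MeCN, 0 °C → rt
Reagents that add atoms: N-bromosuccinimide, O=C1CCC(=O)N1Br
Why: Electrophilic aromatic bromination goes para to the free hydroxyl, the strongest director.

Step 3
Reactants: 3 4-bromo-2-methoxyphenol
Product: 4 (4-bromo-2-methoxyphenoxy)tri(propan-2-yl)silane
Conditions: TIPSCl, imidazole, DMF, rt
Reagents that add atoms: chlorotri(propan-2-yl)silane, CC(C)[Si](Cl)(C(C)C)C(C)C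
Why: Standard phenol silylation; the TIPS ether tolerates the organolithium, hydride and alkoxide steps that follow.

Step 4
Reactants: 4 aryl bromide
Product: 7 [3-methoxy-4-(TIPS-oxy)phenyl]methanol, via aryllithium 5 (not isolated), via aldehyde 6 (not isolated)
Conditions: n-BuLi, THF, −78 °C; DMF; then MeOH, NaBH4, 0 °C
Reagents that add atoms: N,N-dimethylformamide, CN(C)C=O
Why: Bromine–lithium exchange, Bouveault formylation and in-flask borohydride reduction give the benzylic alcohol in one operation.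

Step 5
Reactants: 3 4-bromo-2-methoxyphenol
Product: 8 4-bromo-2-iodo-6-methoxyphenol
Conditions: NIS, CF3CO2H (cat.), MeCN, rt
Reagents that add atoms: N-iodosuccinimide, O=C1CCC(=O)N1I
Why: Electrophilic iodination takes the only free position ortho to the hydroxyl, the para position being blocked by bromine.

Step 6
Reactants: 8 iodophenol; 7 benzylic alcohol
Product: 9 {4-[(4-bromo-2-iodo-6-methoxyphenoxy)methyl]-2-methoxyphenoxy}tri(propan-2-yl)silane
Conditions: PPh3, DIAD, THF, 0 °C → rt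
Reagents that add atoms: none
Why: Mitsunobu etherification of an acidic phenol with a primary benzylic alcohol forms the aryl benzyl ether under neutral conditions.

Step 7
Reactants: 9 aryl iodide; 10 ethyl diazoacetate
Product: 11 ethyl 2-[5-bromo-3-methoxy-2-({3-methoxy-4-(TIPS-oxy)phenyl}methoxy)phenyl]-2-diazoacetate
Conditions: Pd(PPh3)4 (5 mol %), Ag2CO3 (0.5 equiv), Et3N, toluene, rt
Reagents that add atoms: none
Why: Pd-catalysed C–H arylation of the diazoacetate keeps the diazo group and is selective for C–I over C–Br at room temperature.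

Step 8
Reactants: 11 aryl diazoacetate
Product: 12 ethyl (2R,3S)-5-bromo-7-methoxy-2-[3-methoxy-4-(TIPS-oxy)phenyl]-2,3-dihydro-1-benzofuran-3-carboxylate (2,3-cis)
Conditions: Rh2(S-PTTL)4 (dirhodium tetrakis[N-phthaloyl-(S)-tert-leucinate], 2 mol %), toluene, −60 °C
Reagents that add atoms: none
Why: Intramolecular 1,5 C–H insertion of the rhodium carbene into the electron-rich benzylic ether C–H gives the kinetic cis ring, with the chiral carboxylate ligands setting both new stereocentres (C2 R, C3 S).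

Step 9
Reactants: 12 cis ester
Product: 13 [(2R,3R)-5-bromo-7-methoxy-2-[3-methoxy-4-(TIPS-oxy)phenyl]-2,3-dihydro-1-benzofuran-3-yl]methanol
Conditions: iBu2AlH (3 equiv), CH2Cl2, −78 → −20 °C; aq. potassium sodium tartrate
Reagents that add atoms: none
Why: Non-basic hydride reduction of the ester at low temperature leaves the epimerisable cis C3 centre untouched (the descriptor changes only by priority).

Step 10
Reactants: 13 alcohol
Product: 14 TIPS ether of 13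
Conditions: TIPSCl, imidazole, DMF, rt
Reagents that add atoms: chlorotri(propan-2-yl)silane, CC(C)[Si](Cl)(C(C)C)C(C)C
Why: Silylation of the primary alcohol; TIPS is chosen so it cannot migrate under the alkoxide conditions of step 15.

Step 11
Reactants: 14 aryl bromide
Product: 16 DHB-carbaldehyde (2R,3R), via aryllithium 15 (not isolated)
Conditions: n-BuLi, THF, −78 °C; DMF; then H2O
Reagents that add atoms: N,N-dimethylformamide, CN(C)C=O
Why: Bromine–lithium exchange is faster than any deprotonation and Bouveault formylation gives the aldehyde.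

Step 12
Reactants: 17 buta-2,3-dien-1-ol
Product: 18 (buta-2,3-dien-1-yloxy)tri(propan-2-yl)silane
Conditions: TIPSCl, imidazole, CH2Cl2, 0 °C → rt
Reagents that add atoms: chlorotri(propan-2-yl)silane, CC(C)[Si](Cl)(C(C)C)C(C)C
Why: Silylation gives an allene whose silyloxide is a poor leaving group, so the allylcopper of step 13 does not eliminate.

Step 13
Reactants: 16 aldehyde; 18 allene
Product: 20 (1R,2R)-1-DHB-3-Bpin-2-[(TIPS-oxy)methyl]but-3-en-1-ol (1,2-syn), via boryl ether 19 (not isolated)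
Conditions: B2pin2 (1.1 equiv), CuCl (5 mol %), (R,R)-Ph-BPE (6 mol %), NaOt-Bu (10 mol %), THF, 0 °C → rt; aq. NH4Cl
Reagents that add atoms: bis(pinacolato)diboron, CC1(C)OB(OC1(C)C)B1OC(C)(C)C(C)(C)O1
Why: Cu-catalysed borylative allene–aldehyde coupling: the copper–boryl adds to the terminal C=C to give a (Z)-2-boryl allylcopper, which adds through its γ-carbon in a closed six-membered transition state (1,2-syn), the bisphosphine setting the absolute sense at both new centres.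

Step 14
Reactants: 20 alkenylboronate
Product: 22 (1R,2R)-3-bromo-1-DHB-2-[(TIPS-oxy)methyl]but-3-en-1-ol, via dibromide 21 (not isolated)
Conditions: Br2 (1.0 equiv), CH2Cl2, −78 °C; then NaOMe, MeOH, −78 → 0 °C
Reagents that add atoms: bromine, BrBr
Why: Bromination–deboronation: anti addition of Br2 to the 1,1-disubstituted alkenylboronate, then methoxide-triggered anti elimination of boron and the primary bromide, leaves the 2-bromoalkene.

Step 15
Reactants: 22 bromoalkenyl alcohol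
Product: 23 2-({[(1R,2R)-3-bromo-1-DHB-2-[(TIPS-oxy)methyl]but-3-en-1-yl]oxy}methyl)-4,4,5,5-tetramethyl-1,3,2-dioxaborolane
Conditions: NaH, THF, 0 °C; ICH2Bpin, 0 °C → rt
Reagents that add atoms: 2-(iodomethyl)-4,4,5,5-tetramethyl-1,3,2-dioxaborolane, CC1(C)OB(CI)OC1(C)C
Why: Net Williamson etherification (the alkoxide adds to boron and shifts to carbon with loss of iodide, a Matteson-type substitution) gives the α-alkoxymethyl boronate.

Step 16
Reactants: 23 bromoalkene boronate; 4 aryl bromide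
Product: 27 (3S,4R,5R)-5-DHB-3-{[3-methoxy-4-(TIPS-oxy)phenyl]methyl}-4-[(TIPS-oxy)methyl]oxolan-3-ol, via vinyllithium 24 (not isolated), via cyclic borate 25 (not isolated), via boronic ester 26 (not isolated)
Conditions: t-BuLi (2.05 equiv), THF, −78 °C → rt; then 4, Pd(OAc)2 (3 mol %), (Sp,Sp)-MandyPhos (3.6 mol %), NaOTf, THF, 60 °C; then NaOH, H2O2, 0 °C
Reagents that add atoms: hydrogen peroxide, OO
Why: Proposed new method: bromine–lithium exchange closes the vinyllithium onto the tethered Bpin to give the six-membered alkenyl borate 25; the cationic aryl-palladium from 4 then binds the exocyclic methylene and the ring O–CH2 carbon shifts 1,2 from boron to the alkene carbon anti to palladium, contracting the ring to the oxolane, and reductive elimination forms the benzyl C–aryl bond. The borate should react through the half-chair with pseudo-equatorial CH2OTIPS (an axial one clashes with a pinacolato oxygen), which, reinforced by the matched ligand antipode, puts boron trans and the new benzyl group cis to the CH2OTIPS and aryl groups, and stereoretentive oxidation gives the 3S carbinol. The closest known reaction types are Pd-catalysed conjunctive cross-coupling of acyclic alkenylboron ate complexes and radical-triggered ring contraction of cyclic alkenyl borates.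

Step 17
Reactants: 27 tetrakis-TIPS ether
Product: 28 (3S,4R,5R)-5-[(2R,3R)-2-(4-hydroxy-3-methoxyphenyl)-3-(hydroxymethyl)-7-methoxy-2,3-dihydro-1-benzofuran-5-yl]-3-[(4-hydroxy-3-methoxyphenyl)methyl]-4-(hydroxymethyl)oxolan-3-ol (CNP0284796.1)
Conditions: Bu4NF, AcOH, THF, 0 °C → rt
Reagents that add atoms: none
Why: Buffered fluoride desilylation removes all four TIPS groups without acid, so neither cis benzylic ether can epimerise.

## Compound list

1 | benzene-1,2-diol (catechol) | Oc1ccccc1O | starting material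
2 | 2-methoxyphenol | COc1ccccc1O | intermediate
3 | 4-bromo-2-methoxyphenol | COc1cc(Br)ccc1O | intermediate
4 | (4-bromo-2-methoxyphenoxy)tri(propan-2-yl)silane | COc1cc(Br)ccc1O[Si](C(C)C)(C(C)C)C(C)C | intermediate
5 | [3-methoxy-4-(TIPS-oxy)phenyl]lithium | COc1cc([Li])ccc1O[Si](C(C)C)(C(C)C)C(C)C | intermediate
6 | 3-methoxy-4-(TIPS-oxy)benzaldehyde | COc1cc(C=O)ccc1O[Si](C(C)C)(C(C)C)C(C)C | intermediate
7 | [3-methoxy-4-(TIPS-oxy)phenyl]methanol | COc1cc(CO)ccc1O[Si](C(C)C)(C(C)C)C(C)C | intermediate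
8 | 4-bromo-2-iodo-6-methoxyphenol | COc1cc(Br)cc(I)c1O | intermediate
9 | {4-[(4-bromo-2-iodo-6-methoxyphenoxy)methyl]-2-methoxyphenoxy}tri(propan-2-yl)silane | COc1cc(Br)cc(I)c1OCc1ccc(O[Si](C(C)C)(C(C)C)C(C)C)c(OC)c1 | intermediate
10 | ethyl 2-diazoacetate | CCOC(=O)C=[N+]=[N-] | starting material
11 | ethyl 2-[5-bromo-3-methoxy-2-({3-methoxy-4-(TIPS-oxy)phenyl}methoxy)phenyl]-2-diazoacetate | CCOC(=O)C(=[N+]=[N-])c1cc(Br)cc(OC)c1OCc1ccc(O[Si](C(C)C)(C(C)C)C(C)C)c(OC)c1 | intermediate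
12 | ethyl (2R,3S)-5-bromo-7-methoxy-2-[3-methoxy-4-(TIPS-oxy)phenyl]-2,3-dihydro-1-benzofuran-3-carboxylate (cis) | Brc1cc(OC)c2c(c1)[C@H](C(=O)OCC)[C@H](c1ccc(O[Si](C(C)C)(C(C)C)C(C)C)c(OC)c1)O2 | intermediate
13 | [(2R,3R)-5-bromo-7-methoxy-2-[3-methoxy-4-(TIPS-oxy)phenyl]-2,3-dihydro-1-benzofuran-3-yl]methanol (cis) | Brc1cc(OC)c2c(c1)[C@H](CO)[C@H](c1ccc(O[Si](C(C)C)(C(C)C)C(C)C)c(OC)c1)O2 | intermediate
14 | {[(2R,3R)-5-bromo-7-methoxy-2-[3-methoxy-4-(TIPS-oxy)phenyl]-2,3-dihydro-1-benzofuran-3-yl]methoxy}tri(propan-2-yl)silane | Brc1cc(OC)c2c(c1)[C@H](CO[Si](C(C)C)(C(C)C)C(C)C)[C@H](c1ccc(O[Si](C(C)C)(C(C)C)C(C)C)c(OC)c1)O2 | intermediate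
15 | 5-lithio analogue of 14 (DHB-lithium) | [Li]c1cc(OC)c2c(c1)[C@H](CO[Si](C(C)C)(C(C)C)C(C)C)[C@H](c1ccc(O[Si](C(C)C)(C(C)C)C(C)C)c(OC)c1)O2 | intermediate
16 | (2R,3R)-7-methoxy-2-[3-methoxy-4-(TIPS-oxy)phenyl]-3-[(TIPS-oxy)methyl]-2,3-dihydro-1-benzofuran-5-carbaldehyde | O=Cc1cc(OC)c2c(c1)[C@H](CO[Si](C(C)C)(C(C)C)C(C)C)[C@H](c1ccc(O[Si](C(C)C)(C(C)C)C(C)C)c(OC)c1)O2 | intermediate
17 | buta-2,3-dien-1-ol | OCC=C=C | starting material
18 | (buta-2,3-dien-1-yloxy)tri(propan-2-yl)silane | C=C=CCO[Si](C(C)C)(C(C)C)C(C)C | intermediate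
19 | O-Bpin ether of 20 | CC1(C)OB(O[C@@H](c2cc(OC)c3c(c2)[C@H](CO[Si](C(C)C)(C(C)C)C(C)C)[C@H](c4ccc(O[Si](C(C)C)(C(C)C)C(C)C)c(OC)c4)O3)[C@H](C(=C)B5OC(C)(C)C(C)(C)O5)CO[Si](C(C)C)(C(C)C)C(C)C)OC1(C)C | intermediate
20 | (1R,2R)-1-DHB-3-Bpin-2-[(TIPS-oxy)methyl]but-3-en-1-ol (1,2-syn) | O[C@@H](c1cc(OC)c2c(c1)[C@H](CO[Si](C(C)C)(C(C)C)C(C)C)[C@H](c3ccc(O[Si](C(C)C)(C(C)C)C(C)C)c(OC)c3)O2)[C@H](C(=C)B4OC(C)(C)C(C)(C)O4)CO[Si](C(C)C)(C(C)C)C(C)C | intermediate
21 | (1R,2R)-3,4-dibromo-1-DHB-3-Bpin-2-[(TIPS-oxy)methyl]butan-1-ol (both C3 epimers) | O[C@@H](c1cc(OC)c2c(c1)[C@H](CO[Si](C(C)C)(C(C)C)C(C)C)[C@H](c3ccc(O[Si](C(C)C)(C(C)C)C(C)C)c(OC)c3)O2)[C@H](C(Br)(CBr)B4OC(C)(C)C(C)(C)O4)CO[Si](C(C)C)(C(C)C)C(C)C | intermediate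
22 | (1R,2R)-3-bromo-1-DHB-2-[(TIPS-oxy)methyl]but-3-en-1-ol | O[C@@H](c1cc(OC)c2c(c1)[C@H](CO[Si](C(C)C)(C(C)C)C(C)C)[C@H](c3ccc(O[Si](C(C)C)(C(C)C)C(C)C)c(OC)c3)O2)[C@H](C(Br)=C)CO[Si](C(C)C)(C(C)C)C(C)C | intermediate
23 | 2-({[(1R,2R)-3-bromo-1-DHB-2-[(TIPS-oxy)methyl]but-3-en-1-yl]oxy}methyl)-4,4,5,5-tetramethyl-1,3,2-dioxaborolane | CC1(C)OB(CO[C@@H](c2cc(OC)c3c(c2)[C@H](CO[Si](C(C)C)(C(C)C)C(C)C)[C@H](c4ccc(O[Si](C(C)C)(C(C)C)C(C)C)c(OC)c4)O3)[C@H](C(Br)=C)CO[Si](C(C)C)(C(C)C)C(C)C)OC1(C)C | intermediate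
24 | 3-lithio analogue of 23 (vinyllithium) | CC1(C)OB(CO[C@@H](c2cc(OC)c3c(c2)[C@H](CO[Si](C(C)C)(C(C)C)C(C)C)[C@H](c4ccc(O[Si](C(C)C)(C(C)C)C(C)C)c(OC)c4)O3)[C@H](C([Li])=C)CO[Si](C(C)C)(C(C)C)C(C)C)OC1(C)C | intermediate
25 | lithium spiro-borate: boron shared by the pinacolato ring and a 1,3-oxaborinane (O1, C2H2, B3, C4=CH2, C5H–CH2OTIPS, C6H–DHB; C5/C6 as in 23) | [Li+].C=C1[C@H](CO[Si](C(C)C)(C(C)C)C(C)C)[C@H](c3cc(OC)c4c(c3)[C@H](CO[Si](C(C)C)(C(C)C)C(C)C)[C@H](c5ccc(O[Si](C(C)C)(C(C)C)C(C)C)c(OC)c5)O4)OC[B-]12OC(C)(C)C(C)(C)O2 | intermediate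
26 | 2-[(3R,4R,5R)-5-DHB-3-{[3-methoxy-4-(TIPS-oxy)phenyl]methyl}-4-[(TIPS-oxy)methyl]oxolan-3-yl]-4,4,5,5-tetramethyl-1,3,2-dioxaborolane | COc1cc(C[C@@]2(B3OC(C)(C)C(C)(C)O3)CO[C@@H](c4cc(OC)c5c(c4)[C@H](CO[Si](C(C)C)(C(C)C)C(C)C)[C@H](c6ccc(O[Si](C(C)C)(C(C)C)C(C)C)c(OC)c6)O5)[C@H]2CO[Si](C(C)C)(C(C)C)C(C)C)ccc1O[Si](C(C)C)(C(C)C)C(C)C | intermediate
27 | (3S,4R,5R)-5-DHB-3-{[3-methoxy-4-(TIPS-oxy)phenyl]methyl}-4-[(TIPS-oxy)methyl]oxolan-3-ol | COc1cc(C[C@@]2(O)CO[C@@H](c4cc(OC)c5c(c4)[C@H](CO[Si](C(C)C)(C(C)C)C(C)C)[C@H](c6ccc(O[Si](C(C)C)(C(C)C)C(C)C)c(OC)c6)O5)[C@H]2CO[Si](C(C)C)(C(C)C)C(C)C)ccc1O[Si](C(C)C)(C(C)C)C(C)C | intermediate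
28 | (3S,4R,5R)-5-[(2R,3R)-2-(4-hydroxy-3-methoxyphenyl)-3-(hydroxymethyl)-7-methoxy-2,3-dihydro-1-benzofuran-5-yl]-3-[(4-hydroxy-3-methoxyphenyl)methyl]-4-(hydroxymethyl)oxolan-3-ol | COc1cc(C[C@@]2(O)CO[C@@H](c3cc(OC)c4c(c3)[C@H](CO)[C@H](c3ccc(O)c(OC)c3)O4)[C@H]2CO)ccc1O | target

## Step count and risks

Total steps: 17. Longest linear sequence: 15 (steps 1, 2, 3, 4, 6–11, 13–17).

**Step 16 (the proposed ring-contractive conjunctive coupling).** It may fail through direct Suzuki transfer of the alkenyl group, the wrong face, or t-BuLi attack at boron. The fallback uses known chemistry, sets out from 23 and returns at 27. An intramolecular Suzuki–Miyaura coupling of the alkoxymethyl boronate with the vinyl bromide (Pd(OAc)2, RuPhos, K2CO3, toluene/H2O, 85 °C) gives (2R,3R)-2-DHB-4-methylidene-3-[(TIPS-oxy)methyl]oxolane F1. Dimethyldioxirane (acetone, −20 °C) epoxidises F1 from the face opposite the two cis substituents to give the spiro-epoxide with oxygen trans to the aryl and CH2OTIPS groups F2. The Grignard reagent made from 4 and Mg, [3-methoxy-4-(TIPS-oxy)phenyl]magnesium bromide F3, with CuI (10 mol %) in THF at −30 °C opens F2 at its CH2 carbon to give 27.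

**Step 14 (bromination–deboronation).** Br2 may also brominate the alkoxyarenes. The fallback avoids any halogenation of the alkene; it sets out from 20 and returns at the cyclic borate 25. Alkylation of 20 (KH, ICH2SnBu3, THF, 0 °C) gives the tributylstannylmethyl ether F4. Tin–iodine exchange (I2, CH2Cl2, 0 °C) gives the iodomethyl ether F5, used crude. Iodine–lithium exchange (t-BuLi, 2 equiv, THF/Et2O, −100 °C) gives the α-alkoxymethyllithium F6, which closes onto the alkenyl-Bpin to give the same borate 25. The Pd/aryl bromide and oxidation stages of step 16 then follow, with extra NaOTf to hold back iodide.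

**Step 13 (Cu-catalysed three-component coupling).** The risks are the syn/anti ratio, the enantioselectivity on this hindered aldehyde, and elimination of silyloxide from the allylcopper. The fallback sets out from 18 and 16 and returns at 19 (hence 20). Pt-catalysed diboration of 18 (Pt(dba)2, PCy3, B2pin2, toluene, 50 °C) gives the (Z)-2,3-bis(boryl)alkene F7. Chiral phosphoric acid-catalysed allylboration of 16 with F7 ((R)-TRIP, toluene, −30 °C) goes through a chair transition state, so the Z reagent again gives the syn adduct 19, which is hydrolysed to 20 on work-up.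

## Further compounds

F1 | step 16 | (2R,3R)-2-DHB-4-methylidene-3-[(TIPS-oxy)methyl]oxolane | C=C1CO[C@@H](c2cc(OC)c3c(c2)[C@H](CO[Si](C(C)C)(C(C)C)C(C)C)[C@H](c4ccc(O[Si](C(C)C)(C(C)C)C(C)C)c(OC)c4)O3)[C@H]1CO[Si](C(C)C)(C(C)C)C(C)C
F2 | step 16 | spiro-epoxide of F1 (1,5-dioxaspiro[2.4]heptane; epoxide O trans to the DHB and CH2OTIPS groups) | C1O[C@@]12CO[C@@H](c3cc(OC)c4c(c3)[C@H](CO[Si](C(C)C)(C(C)C)C(C)C)[C@H](c5ccc(O[Si](C(C)C)(C(C)C)C(C)C)c(OC)c5)O4)[C@H]2CO[Si](C(C)C)(C(C)C)C(C)C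
F3 | step 16 | [3-methoxy-4-(TIPS-oxy)phenyl]magnesium bromide | COc1cc([Mg]Br)ccc1O[Si](C(C)C)(C(C)C)C(C)C
F4 | step 14 | tributyl({[(1R,2R)-1-DHB-3-Bpin-2-[(TIPS-oxy)methyl]but-3-en-1-yl]oxy}methyl)stannane | CCCC[Sn](CCCC)(CCCC)CO[C@@H](c1cc(OC)c2c(c1)[C@H](CO[Si](C(C)C)(C(C)C)C(C)C)[C@H](c3ccc(O[Si](C(C)C)(C(C)C)C(C)C)c(OC)c3)O2)[C@H](C(=C)B4OC(C)(C)C(C)(C)O4)CO[Si](C(C)C)(C(C)C)C(C)C
F5 | step 14 | iodomethyl ether of 20 | ICO[C@@H](c1cc(OC)c2c(c1)[C@H](CO[Si](C(C)C)(C(C)C)C(C)C)[C@H](c3ccc(O[Si](C(C)C)(C(C)C)C(C)C)c(OC)c3)O2)[C@H](C(=C)B4OC(C)(C)C(C)(C)O4)CO[Si](C(C)C)(C(C)C)C(C)C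
F6 | step 14 | lithiomethyl ether of 20 | [Li]CO[C@@H](c1cc(OC)c2c(c1)[C@H](CO[Si](C(C)C)(C(C)C)C(C)C)[C@H](c3ccc(O[Si](C(C)C)(C(C)C)C(C)C)c(OC)c3)O2)[C@H](C(=C)B4OC(C)(C)C(C)(C)O4)CO[Si](C(C)C)(C(C)C)C(C)C
F7 | step 13 | (Z)-[2,3-bis(Bpin)but-2-en-1-yl... i.e. (Z)-{[3,4-bis(Bpin)but-2-en-1-yl]oxy}tri(propan-2-yl)silane | CC1(C)OB(C/C(=C\CO[Si](C(C)C)(C(C)C)C(C)C)B2OC(C)(C)C(C)(C)O2)OC1(C)C
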